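## The problem

The target is a (3R)-isoflavan: a chroman (O1, C2–C4, C4a, C8a) whose C3, the only stereocentre (the [C@H] of the SMILES is R), carries ring B. Ring A is a phloroglucinol in which all three oxygens differ (methyl ether at C5, free hydroxyl at C7, ring ether at C8a), and its prenyl group sits at C6, between O5 and O7, not at C8. Ring B is a 2-hydroxy-1,4-benzoquinone (carbonyls at C2' and C5', hydroxyl at C4') with a second prenyl group at C3', again between two oxygens. With no second stereocentre to relay from, C3 must be set by a chiral catalyst. It lies next to the benzylic C4 and, in the target, in a vinylogous α-position of the quinone, so it must not meet conditions that ionise C4 reversibly or enolise the quinone for long. The two trisubstituted alkenes exclude catalytic hydrogenation and hydrogenolysis and make strong acid dangerous, because each prenyl group has a hydroxyl neighbour that can close a chroman ring. The hydroxyquinone is sensitive to nucleophiles, reductants and base, and both arenes are electron-rich enough to be over-oxidised. The feature that opens ring A to a short construction is its polyketide pattern: oxygens at C5, C7 and C8a alternate with carbon substituents at C4a and C6, as in a 3,5,7-triketo ester folded by Claisen condensation, the chain methylene C4a being acylated by the ester carbon C8a. A 2-pyrone is an isolable form of that chain in which the middle oxygen (future O7) is already an enol ether and a pyrone C5 substituent ends at C6; what the folding does not do is tell O5 from O8a, and that has to be solved separately.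

## Retrosynthesis

**Target 25 back to isoflavan 22.** No skeletal bond is cut; only the oxidation level of ring B and two O-substituents change. The hydroxyquinone is traced to the 4'-methoxyquinone 23 and this to the trimethyl ether of ring B in 22. Carrying a quinone through the reductive steps that set C3 is not possible, so ring B travels as an inert 1,2,4-trimethoxyarene and O7 stays masked until the last flask. The forward steps must oxidise ring B in the presence of ring A and two alkenes, then exchange one vinylogous ester oxygen and remove one acetal.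

**Isoflavan 22 back to isoflavanone 20.** The two C4–H bonds are traced to the C4 carbonyl through the cis-alcohol 21. This is preferred to a C3–C1' or C2–C3 bond construction with a chiral auxiliary because in 20 the stereocentre is epimerisable. A transfer hydrogenation with dynamic kinetic resolution can therefore convert the whole racemate into one cis-alcohol and set C3 without any stoichiometric chiral material. The forward sequence needs a catalyst that tolerates a ketone flanked by the C5 methoxy group, and a deoxygenation that leaves C3 alone.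

**Isoflavanone 20 back to deoxybenzoin 15.** The bonds O1–C2 and C2–C3 are cut, C2 coming from a one-carbon electrophile that is attached to the activated methylene and then closed on by a phenol. Direct closure of the dihydroxy ketone 15 would let either phenol react, and an intramolecular closure discriminates poorly between an oxygen next to H and one next to prenyl. The decision is therefore moved to an intermolecular reaction with a bulky chlorosilane. The less hindered phenol (future O1) is silylated (16), the chelated, prenyl-flanked phenol is methylated (17), and fluoride then releases the only phenoxide (18) that can close ring C. This costs one step more than direct closure and removes the regiochemical doubt.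

**Deoxybenzoin 15 back to pyrone 13.** The C4a–C8a bond is cut and ring A is unfolded to the open-chain keto ester 14, whose lactone form is the pyrone 13. Against the neighbouring option of acylating a ready-made prenylphloroglucinol, this cut creates the aromatic ring and places its five substituents in one operation, with the prenyl group fixed at C6 by its position on the pyrone. The precursor has no arene in ring A at all. The forward reaction must fold in Claisen and not aldol mode and must keep the enol ether that marks O7.

**Pyrone 13 back to pyrone 6 and aldehyde 11.** The bond between the pyrone side-chain methylene and the ketone carbon is cut, at the alcohol oxidation level (12). An aldol addition followed by oxidation is chosen over direct acylation with an arylacetic ester, because that ester is as acidic as the pyrone methyl group and would be enolised instead of attacked. This is the convergent junction; both halves carry their prenyl group already.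

**Pyrone 6 back to methyl acetoacetate 1 and prenyl bromide 2.** The lactone C–O bond and two C–C bonds at the γ-carbon of an acetoacetate are cut: 6 from hydroxypyrone 5, 5 from the diketo ester 4, 4 from the γ-prenyl keto ester 3. A one-step pyrone synthesis from a methyl ketone and a malonyl dihalide would be shorter. It liberates hydrogen chloride next to a trisubstituted alkene and leaves the side of enolisation open, so two successive dianion operations, each of a well-known type, are preferred.

**Aldehyde 11 back to 2,4,5-trimethoxybenzaldehyde 7.** The aryl–prenyl bond is cut at the position between two methoxy groups, which is the site of directed lithiation; the aldehyde is traced through acetal 10 and 9 and the enol ether 8 to 7 by one-carbon homologation. Homologation before lithiation is chosen because a benzaldehyde acetal would direct the base to the other free ring position, whereas the homologous acetal 9 does not.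

## Roads not taken

**Alternative 1:** The cut is through C3–C1' and, after notional reclosure of a furan ring, C4–O(2'). In the forward step a ring A chromene, 5-methoxy-6-prenyl-7-(triisopropylsilyloxy)-2H-chromene A3, and 2-methoxy-3-prenyl-1,4-benzoquinone A2 combine under a chiral tetravalent titanium TADDOLate prepared from Ti(OiPr)2Cl2. The formal [3+2] addition gives the cis-pterocarpan A1, and the benzylic C–O bond is opened reductively afterwards.
- Merits: the road is highly convergent, and the C3–C1' bond and the stereocentre arise in one event. Ring B arrives almost at the quinone level, so the harsh oxidative demethylation of the chosen plan would be replaced by oxidation of a hydroquinone monoether; in this respect the alternative is better.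
- Weak points: A3 still needs the fully differentiated ring A, made by substitution chemistry with the C6 against C8 question open. The two prenyl alkenes are themselves competent partners for a Lewis-acid-activated alkoxyquinone. The 5,7-dioxygenated chromene is prone to ionisation under titanium. The promoter is usually needed in stoichiometric amount, with substrate-dependent selectivity. Ring opening of A1 cannot use hydrogenolysis and would pass through the same C4 cation as step 16.
- Comparison: the alternative would be shorter by perhaps a third. The chosen plan sets against this a ring A whose pattern is fixed by construction, no competition between alkenes, and a reduction-based stereocontrol with broad precedent on isoflavanones.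

**Alternative 2:** The cut is the C1'–C2' bond of ring B. A squarate-derived 4-alkynyl-4-hydroxycyclobutenone A5, whose alkyne carries the chroman, opens on heating to a vinylketene that closes on the alkyne and gives the methoxyquinone A4, identical with compound 23.
- Merits: ring B is built with every substituent placed by squarate chemistry, under neutral thermal conditions and without any oxidant near ring A. This is better than step 17 of the chosen plan.
- Weak points: the stereocentre would sit on a 3-ethynylchroman, a centre that is not epimerisable at that stage and for which no dynamic resolution exists. Its usual precursor, a 3-formylchroman, is epimerisable under the basic homologation conditions. Ring A and its regiochemistry remain unsolved. The ring expansion can divert to cyclopentenediones. The endgame after A4 is the same as here.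
- Comparison: the alternative removes the ring B oxidation risk but introduces a harder stereochemical problem. The chosen plan solves ring A and C3 with precedented steps, and the squarate route is the natural replacement for ring B should step 17 fail.

**Alternative 3:** The cuts are the C5–OMe bond and the C6–CH2 bond of the prenyl group. CsF releases a C5–C6 aryne from the silyl triflate A7. The oxygen of 3-methoxy-3-methylbut-1-ene A8 adds at C5 (remote from the C7 acetal, as 3-alkoxyarynes require), and the zwitterion transfers the allyl group to C6 through a six-membered Claisen-type shift, giving A6, identical with compound 22.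
- Merits: the vicinal OMe/prenyl pair is installed with certain regiochemistry under mild conditions, and O5 arrives methylated. The alternative therefore does not need the temporary silyl differentiation of O5 from O8a that costs the chosen plan part of steps 12 to 14, a real advantage.
- Weak points: dialkyl ethers are weak aryne traps, and ene reaction with the ring B prenyl group or cycloaddition to the electron-rich ring B can compete. A7 needs an isoflavan with an ortho-silyl triflate on ring A, which is several steps of arene chemistry on a substrate whose stereocentre is already set. No ring and no stereocentre are formed, so nothing is gained in convergence.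
- Comparison: the chosen plan sets against the regiochemical advantage the creation of ring A from acyclic material in one precedented step, whereas the aryne step rests on a thinly documented reaction class.

Key step: step 11

Assumption: steps run with lithium, sodium or magnesium bases are quenched with aqueous NH4Cl or dilute HCl, so that the metals end as their chlorides.

Abbreviations in names: prenyl = 3-methylbut-2-en-1-yl; Ar = 2,4,5-trimethoxy-3-prenylphenyl; MOM = methoxymethyl; TIPS = triisopropylsilyl.

## Route

Step 1
Reactants: 1 methyl acetoacetate; 2 prenyl bromide (1-bromo-3-methylbut-2-ene)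
Product: 3 methyl 7-methyl-3-oxooct-6-enoate
Conditions: NaH, THF, 0 °C; n-BuLi, 0 °C; then 2, 0 °C to rt
Reagents that add atoms: none
Why: Huckin–Weiler γ-alkylation: the dianion of the β-keto ester reacts at its terminal, more basic carbon, and the primary allylic bromide is taken by SN2 so the prenyl unit stays linear.

Step 2
Reactants: 3 methyl 7-methyl-3-oxooct-6-enoate
Product: 4 methyl 4-prenyl-3,5-dioxohexanoate (racemic at C4, largely enolised)
Conditions: NaH, THF, 0 °C; n-BuLi, 0 °C; MeC(O)N(OMe)Me, −78 to 0 °C
Reagents that add atoms: N-methoxy-N-methylacetamide, CC(=O)N(C)OC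
Why: A second dianion forms at the γ-carbon (C4) and is acylated by the Weinreb amide; the chelated tetrahedral adduct survives until work-up, so the more acidic product cannot quench unreacted dianion and no double addition occurs.

Step 3
Reactants: 4 methyl 4-prenyl-3,5-dioxohexanoate
Product: 5 4-hydroxy-6-methyl-5-prenyl-2H-pyran-2-one
Conditions: DBU, toluene, 80 °C; then dilute HCl
Reagents that add atoms: none
Why: Base-mediated lactonisation of a 3,5-diketo ester: the enolate oxygen of the C5 ketone attacks the ester (6-exo-trig) and methanol is lost, the standard route to 4-hydroxy-2-pyrones.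

Step 4
Reactants: 5 4-hydroxy-6-methyl-5-prenyl-2H-pyran-2-one
Product: 6 4-(methoxymethoxy)-6-methyl-5-prenyl-2H-pyran-2-one
Conditions: MOMCl, i-Pr2NEt, CH2Cl2, 0 °C to rt
Reagents that add atoms: chloromethyl methyl ether, COCCl
Why: O-Alkylation of the vinylogous acid with a hard electrophile occurs at O4; the acetal is base-stable and will mark the future O7.

Step 5
Reactants: 7 2,4,5-trimethoxybenzaldehyde
Product: 8 1,2,4-trimethoxy-5-(2-methoxyethenyl)benzene (E/Z mixture)
Conditions: Ph3P(CH2OMe)Cl, KOt-Bu, THF, 0 °C to rt
Reagents that add atoms: (methoxymethyl)triphenylphosphonium chloride, COC[P+](c1ccccc1)(c1ccccc1)c1ccccc1.[Cl-]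
Why: Wittig methoxymethylenation, the usual one-carbon homologation of an aryl aldehyde; the alkene geometry is of no consequence.

Step 6
Reactants: 8 1,2,4-trimethoxy-5-(2-methoxyethenyl)benzene
Product: 9 1-(2,2-dimethoxyethyl)-2,4,5-trimethoxybenzene
Conditions: MeOH, TsOH·H2O (cat.), 50 °C
Reagents that add atoms: methanol, CO
Why: Acid-catalysed addition of methanol to the enol ether gives the dimethyl acetal, a form of the arylacetaldehyde that tolerates butyllithium.

Step 7
Reactants: 9 1-(2,2-dimethoxyethyl)-2,4,5-trimethoxybenzene; 2 prenyl bromide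
Product: 10 1-(2,2-dimethoxyethyl)-2,4,5-trimethoxy-3-prenylbenzene
Conditions: n-BuLi, TMEDA, THF, 0 °C; CuBr·SMe2, −40 °C; then 2, −40 to 0 °C
Reagents that add atoms: none
Why: Directed ortho-metalation takes the ring hydrogen flanked by two methoxy groups, kinetically the most acidic site; transmetalation to copper gives clean SN2 coupling with the allylic bromide.

Step 8
Reactants: 10 1-(2,2-dimethoxyethyl)-2,4,5-trimethoxy-3-prenylbenzene
Product: 11 2-(2,4,5-trimethoxy-3-prenylphenyl)acetaldehyde (ArCH2CHO)
Conditions: 2 M HCl, THF, 0 °C to rt; used at once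
Reagents that add atoms: water, O
Why: Acetal hydrolysis under dilute acid; the ring has no free hydroxyl, so the prenyl group has no partner for cyclisation, and the sensitive aldehyde is not stored.

Step 9
Reactants: 6 4-(methoxymethoxy)-6-methyl-5-prenyl-2H-pyran-2-one; 11 ArCH2CHO
Product: 12 6-(3-Ar-2-hydroxypropyl)-4-(methoxymethoxy)-5-prenyl-2H-pyran-2-one (racemic)
Conditions: LiN(i-Pr)2, THF, −78 °C; then 11, −78 °C; aq. NH4Cl
Reagents that add atoms: none
Why: The 6-methyl group of a 4-alkoxy-2-pyrone is deprotonated to an extended dienolate (vinylogous aldol); addition to the aldehyde at −78 °C outruns its enolisation, and the new carbinol centre is removed in the next step.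

Step 10
Reactants: 12 6-(3-Ar-2-hydroxypropyl)-4-(methoxymethoxy)-5-prenyl-2H-pyran-2-one
Product: 13 4-(methoxymethoxy)-6-(3-Ar-2-oxopropyl)-5-prenyl-2H-pyran-2-one
Conditions: Dess–Martin periodinane, NaHCO3, CH2Cl2, 0 °C to rt
Reagents that add atoms: none
Why: Dess–Martin oxidation of a secondary alcohol under buffered, non-acidic conditions spares the alkenes, the acetal and the electron-rich arene.

Step 11
Reactants: 13 4-(methoxymethoxy)-6-(3-Ar-2-oxopropyl)-5-prenyl-2H-pyran-2-one
Product: 15 1-[2,6-dihydroxy-4-(methoxymethoxy)-3-prenylphenyl]-2-Ar-ethan-1-one, via ring-opened methyl ester 14 (not isolated)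
Conditions: Mg(OMe)2, MeOH, reflux; then cold 0.5 M HCl
Reagents that add atoms: none
Why: Mg(OMe)2 turns the β-dicarbonyl unit of 13 into a magnesium chelate and delivers methoxide to the lactone carbonyl, opening the ring to ester 14, in which the ester and the diketone arm stay cis on the enol ether double bond inherited from the pyrone. The doubly activated methylene (future C4a) then attacks the ester carbonyl (future C8a) in a Claisen condensation of Dieckmann type, forming the C4a–C8a bond; the closure is 6-exo-trig at the ester and enolendo for the enolate, an allowed mode. Loss of methoxide and enolisation give the aromatic acylphloroglucinol 15. The closest known reaction is the Mg(OMe)2-induced cyclisation of 6-(2-oxoalkyl)-4-methoxy-2-pyrones and of free 3,5,7-triketo esters to acylphloroglucinols. No stereocentre is formed, and the methine of 14 is lost on aromatisation. The step needs Claisen and not aldol folding and C- and not O-acylation: the enol ether at the middle carbonyl removes the nucleophilic methylene that an aldol closure would use, and the magnesium template favours attack through carbon. The same enol ether leaves O7 protected beside two new free phenols, and the pyrone C5 prenyl group ends at C6.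

Step 12
Reactants: 15 1-[2,6-dihydroxy-4-(methoxymethoxy)-3-prenylphenyl]-2-Ar-ethan-1-one
Product: 16 1-[2-hydroxy-4-(methoxymethoxy)-3-prenyl-6-(triisopropylsilyloxy)phenyl]-2-Ar-ethan-1-one
Conditions: i-Pr3SiCl (1.1 equiv), imidazole, DMF, 0 °C to rt
Reagents that add atoms: chlorotriisopropylsilane, CC(C)[Si](Cl)(C(C)C)C(C)C
Why: Silylation with a bulky chlorosilane should go to the phenol flanked by H and not to the one wedged between the acyl and prenyl groups, which stays hydrogen-bonded to the ketone.

Step 13
Reactants: 16 1-[2-hydroxy-4-(methoxymethoxy)-3-prenyl-6-(triisopropylsilyloxy)phenyl]-2-Ar-ethan-1-one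
Product: 17 1-[2-methoxy-4-(methoxymethoxy)-3-prenyl-6-(triisopropylsilyloxy)phenyl]-2-Ar-ethan-1-one
Conditions: Me2SO4, K2CO3, acetone, reflux
Reagents that add atoms: dimethyl sulfate, COS(=O)(=O)OC
Why: Williamson methylation of a chelated ortho-acyl phenol under classical conditions; carbonate in dry acetone should leave the aryl TIPS ether intact and is too weak to C-methylate the benzylic methylene appreciably.

Step 14
Reactants: 17 1-[2-methoxy-4-(methoxymethoxy)-3-prenyl-6-(triisopropylsilyloxy)phenyl]-2-Ar-ethan-1-one
Product: 20 rac-5-methoxy-7-(methoxymethoxy)-6-prenyl-3-Ar-2,3-dihydro-4H-chromen-4-one, via free phenol 18 (not isolated), via α-methylene ketone 19 (not isolated)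
Conditions: Bu4NF, THF, 0 °C; then (CH2O)n, Et2NH, MeOH, 60 °C
Reagents that add atoms: paraformaldehyde (formaldehyde), C=O
Why: Fluoride frees the single phenol 18; Mannich-type α-methylenation of the deoxybenzoin gives enone 19, and the phenoxide closes ring C by 6-endo-trig oxa-Michael addition, the usual isoflavanone synthesis. Only one phenol is present, so the regiochemistry is fixed, and C3 is formed racemic.

Step 15
Reactants: 20 rac-5-methoxy-7-(methoxymethoxy)-6-prenyl-3-Ar-2,3-dihydro-4H-chromen-4-one
Product: 21 (3R,4R)-5-methoxy-7-(methoxymethoxy)-6-prenyl-3-Ar-3,4-dihydro-2H-chromen-4-ol (cis)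
Conditions: RuCl[(R,R)-TsDPEN](p-cymene) (2 mol %), HCO2H–Et3N (5:2), EtOAc, 40 °C
Reagents that add atoms: none
Why: Noyori–Ikariya transfer hydrogenation with dynamic kinetic resolution: C3 epimerises through the enol under Et3N, and the (R,R)-catalyst, which gives (R)-carbinols from aryl ketones, should reduce the (3R)-ketone preferentially to the cis-alcohol, setting C3 and C4 together. The ruthenium hydride does not touch isolated trisubstituted alkenes.

Step 16
Reactants: 21 (3R,4R)-5-methoxy-7-(methoxymethoxy)-6-prenyl-3-Ar-3,4-dihydro-2H-chromen-4-ol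
Product: 22 (3R)-5-methoxy-7-(methoxymethoxy)-6-prenyl-3-Ar-3,4-dihydro-2H-chromene
Conditions: Et3SiH, CF3CO2H, CH2Cl2, −40 °C
Reagents that add atoms: none
Why: Ionic hydrogenation: the C4 cation, stabilised by O1, 5-OMe and 7-OMOM, forms at low temperature and is captured by the silane before alkene protonation or acetal cleavage can compete. C3 is not involved and should keep its configuration.

Step 17
Reactants: 22 (3R)-5-methoxy-7-(methoxymethoxy)-6-prenyl-3-Ar-3,4-dihydro-2H-chromene
Product: 23 2-methoxy-5-[(3R)-5-methoxy-7-(methoxymethoxy)-6-prenyl-3,4-dihydro-2H-chromen-3-yl]-3-prenylcyclohexa-2,5-diene-1,4-dione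
Conditions: (NH4)2Ce(NO3)6, MeCN–H2O, 0 °C
Reagents that add atoms: water, O
Why: Oxidative demethylation by tetravalent cerium: the 1,2,4-trialkoxy ring B has the lowest oxidation potential and its para pair (2',5') gives the para-quinone with the 4'-methoxy group kept. Prenyl side chains tolerate this oxidation, as in ubiquinone syntheses, and an ortho-quinone isomer would converge in step 18.

Step 18
Reactants: 23 2-methoxy-5-[(3R)-5-methoxy-7-(methoxymethoxy)-6-prenyl-3,4-dihydro-2H-chromen-3-yl]-3-prenylcyclohexa-2,5-diene-1,4-dione
Product: 25 2-hydroxy-5-[(3R)-7-hydroxy-5-methoxy-6-prenyl-3,4-dihydro-2H-chromen-3-yl]-3-prenylcyclohexa-2,5-diene-1,4-dione (target), via MOM-protected hydroxyquinone 24 (not isolated)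
Conditions: 1 M NaOH, THF, 0 °C, argon; then HCl to pH 1, THF–H2O, 40 °C
Reagents that add atoms: sodium hydroxide, [Na+].[OH-]
Why: Hydroxide replaces the methoxy group of the vinylogous ester by addition–elimination, giving the deactivated hydroxyquinone anion while ring A is still protected; acidification then hydrolyses the aryl MOM acetal. Water and not methanol is the solvent, so the hydroxyquinone is not re-etherified.

## Compound list

1 | methyl acetoacetate | COC(=O)CC(C)=O | starting material
2 | prenyl bromide (1-bromo-3-methylbut-2-ene) | CC(C)=CCBr | starting material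
3 | methyl 7-methyl-3-oxooct-6-enoate | COC(=O)CC(=O)CCC=C(C)C | intermediate
4 | methyl 4-(3-methylbut-2-en-1-yl)-3,5-dioxohexanoate (racemic) | COC(=O)CC(=O)C(CC=C(C)C)C(C)=O | intermediate
5 | 4-hydroxy-6-methyl-5-(3-methylbut-2-en-1-yl)-2H-pyran-2-one | CC1=C(CC=C(C)C)C(O)=CC(=O)O1 | intermediate
6 | 4-(methoxymethoxy)-6-methyl-5-(3-methylbut-2-en-1-yl)-2H-pyran-2-one | CC1=C(CC=C(C)C)C(OCOC)=CC(=O)O1 | intermediate
7 | 2,4,5-trimethoxybenzaldehyde | COc1cc(OC)c(C=O)cc1OC | starting material
8 | 1,2,4-trimethoxy-5-(2-methoxyethenyl)benzene (E/Z mixture) | COC=Cc1cc(OC)c(OC)cc1OC | intermediate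
9 | 1-(2,2-dimethoxyethyl)-2,4,5-trimethoxybenzene | COC(OC)Cc1cc(OC)c(OC)cc1OC | intermediate
10 | 1-(2,2-dimethoxyethyl)-2,4,5-trimethoxy-3-(3-methylbut-2-en-1-yl)benzene | COC(OC)Cc1cc(OC)c(OC)c(CC=C(C)C)c1OC | intermediate
11 | 2-[2,4,5-trimethoxy-3-(3-methylbut-2-en-1-yl)phenyl]acetaldehyde | O=CCc1cc(OC)c(OC)c(CC=C(C)C)c1OC | intermediate
12 | 6-{2-hydroxy-3-[2,4,5-trimethoxy-3-(3-methylbut-2-en-1-yl)phenyl]propyl}-4-(methoxymethoxy)-5-(3-methylbut-2-en-1-yl)-2H-pyran-2-one (racemic) | O=C1OC(CC(O)Cc2cc(OC)c(OC)c(CC=C(C)C)c2OC)=C(CC=C(C)C)C(OCOC)=C1 | intermediate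
13 | 4-(methoxymethoxy)-5-(3-methylbut-2-en-1-yl)-6-{2-oxo-3-[2,4,5-trimethoxy-3-(3-methylbut-2-en-1-yl)phenyl]propyl}-2H-pyran-2-one | O=C1OC(CC(=O)Cc2cc(OC)c(OC)c(CC=C(C)C)c2OC)=C(CC=C(C)C)C(OCOC)=C1 | intermediate
14 | methyl (2E)-3-(methoxymethoxy)-4-(3-methylbut-2-en-1-yl)-5,7-dioxo-8-[2,4,5-trimethoxy-3-(3-methylbut-2-en-1-yl)phenyl]oct-2-enoate (ester and C4 cis on the double bond; present as its magnesium enolate) | COC(=O)/C=C(OCOC)\C(CC=C(C)C)C(=O)CC(=O)Cc1cc(OC)c(OC)c(CC=C(C)C)c1OC | intermediate
15 | 1-[2,6-dihydroxy-4-(methoxymethoxy)-3-(3-methylbut-2-en-1-yl)phenyl]-2-[2,4,5-trimethoxy-3-(3-methylbut-2-en-1-yl)phenyl]ethan-1-one | COCOc1cc(O)c(C(=O)Cc2cc(OC)c(OC)c(CC=C(C)C)c2OC)c(O)c1CC=C(C)C | intermediate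
16 | 1-[2-hydroxy-4-(methoxymethoxy)-3-(3-methylbut-2-en-1-yl)-6-(triisopropylsilyloxy)phenyl]-2-[2,4,5-trimethoxy-3-(3-methylbut-2-en-1-yl)phenyl]ethan-1-one | COCOc1cc(O[Si](C(C)C)(C(C)C)C(C)C)c(C(=O)Cc2cc(OC)c(OC)c(CC=C(C)C)c2OC)c(O)c1CC=C(C)C | intermediate
17 | 1-[2-methoxy-4-(methoxymethoxy)-3-(3-methylbut-2-en-1-yl)-6-(triisopropylsilyloxy)phenyl]-2-[2,4,5-trimethoxy-3-(3-methylbut-2-en-1-yl)phenyl]ethan-1-one | COCOc1cc(O[Si](C(C)C)(C(C)C)C(C)C)c(C(=O)Cc2cc(OC)c(OC)c(CC=C(C)C)c2OC)c(OC)c1CC=C(C)C | intermediate
18 | 1-[6-hydroxy-2-methoxy-4-(methoxymethoxy)-3-(3-methylbut-2-en-1-yl)phenyl]-2-[2,4,5-trimethoxy-3-(3-methylbut-2-en-1-yl)phenyl]ethan-1-one | COCOc1cc(O)c(C(=O)Cc2cc(OC)c(OC)c(CC=C(C)C)c2OC)c(OC)c1CC=C(C)C | intermediate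
19 | 1-[6-hydroxy-2-methoxy-4-(methoxymethoxy)-3-(3-methylbut-2-en-1-yl)phenyl]-2-[2,4,5-trimethoxy-3-(3-methylbut-2-en-1-yl)phenyl]prop-2-en-1-one | COCOc1cc(O)c(C(=O)C(=C)c2cc(OC)c(OC)c(CC=C(C)C)c2OC)c(OC)c1CC=C(C)C | intermediate
20 | rac-5-methoxy-7-(methoxymethoxy)-6-(3-methylbut-2-en-1-yl)-3-[2,4,5-trimethoxy-3-(3-methylbut-2-en-1-yl)phenyl]-2,3-dihydro-4H-chromen-4-one | COc1c(CC=C(C)C)c(OCOC)cc2c1C(=O)C(c1cc(OC)c(OC)c(CC=C(C)C)c1OC)CO2 | intermediate
21 | (3R,4R)-5-methoxy-7-(methoxymethoxy)-6-(3-methylbut-2-en-1-yl)-3-[2,4,5-trimethoxy-3-(3-methylbut-2-en-1-yl)phenyl]-3,4-dihydro-2H-chromen-4-ol (3,4-cis) | COc1c(CC=C(C)C)c(OCOC)cc2c1[C@H](O)[C@H](c1cc(OC)c(OC)c(CC=C(C)C)c1OC)CO2 | intermediate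
22 | (3R)-5-methoxy-7-(methoxymethoxy)-6-(3-methylbut-2-en-1-yl)-3-[2,4,5-trimethoxy-3-(3-methylbut-2-en-1-yl)phenyl]-3,4-dihydro-2H-chromene | COc1c(CC=C(C)C)c(OCOC)cc2c1C[C@H](c1cc(OC)c(OC)c(CC=C(C)C)c1OC)CO2 | intermediate
23 | 2-methoxy-5-[(3R)-5-methoxy-7-(methoxymethoxy)-6-(3-methylbut-2-en-1-yl)-3,4-dihydro-2H-chromen-3-yl]-3-(3-methylbut-2-en-1-yl)cyclohexa-2,5-diene-1,4-dione | COc1c(CC=C(C)C)c(OCOC)cc2c1C[C@H](C1=CC(=O)C(OC)=C(CC=C(C)C)C1=O)CO2 | intermediate
24 | 2-hydroxy-5-[(3R)-5-methoxy-7-(methoxymethoxy)-6-(3-methylbut-2-en-1-yl)-3,4-dihydro-2H-chromen-3-yl]-3-(3-methylbut-2-en-1-yl)cyclohexa-2,5-diene-1,4-dione | COc1c(CC=C(C)C)c(OCOC)cc2c1C[C@H](C1=CC(=O)C(O)=C(CC=C(C)C)C1=O)CO2 | intermediate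
25 | 2-hydroxy-5-[(3R)-7-hydroxy-5-methoxy-6-(3-methylbut-2-en-1-yl)-3,4-dihydro-2H-chromen-3-yl]-3-(3-methylbut-2-en-1-yl)cyclohexa-2,5-diene-1,4-dione (CNP0148998.1) | COc1c(CC=C(C)C)c(O)cc2c1C[C@H](C1=CC(=O)C(O)=C(CC=C(C)C)C1=O)CO2 | target

## Step count and least certain steps

Total step count: 18. Longest linear sequence: 14 steps (steps 1–4 and 9–18; the ring B branch, steps 5–8 and 9–18, is equally long).

**Step 11 (key step).** Two processes could defeat it. The open-chain ester may return to the lactone or close through oxygen to a 4-pyranone instead of being acylated at carbon, since the reacting methylene sits beside a ketone whose other neighbour is the acidic, prenyl-bearing methine. Methoxide may also exchange the MOM enol ether by addition–elimination, which would erase the marking of O7. The fallback changes the substrate so that the other ortho bond (C4a–C5) is closed to the same product. It sets out from 2 and 11 and returns at 15. Commercial 4-hydroxy-6-methyl-2H-pyran-2-one F1 is C-prenylated at its nucleophilic C3 with 2 (DBU, MeCN) to give 4-hydroxy-6-methyl-3-prenyl-2H-pyran-2-one F2. Protection with MOMCl and i-Pr2NEt gives 4-(methoxymethoxy)-6-methyl-3-prenyl-2H-pyran-2-one F3. Deprotonation with LiN(i-Pr)2 and addition to 11 gives the aldol adduct 6-(3-Ar-2-hydroxypropyl)-4-(methoxymethoxy)-3-prenyl-2H-pyran-2-one F4, and Dess–Martin oxidation gives 4-(methoxymethoxy)-6-(3-Ar-2-oxopropyl)-3-prenyl-2H-pyran-2-one F5. The open form of F5 has no sp3 methine and an unhindered nucleophilic arm, and Mg(OMe)2 in methanol should fold it to 15. This pyrone is held in reserve because its ester carbonyl, on a tetrasubstituted alkene carbon, is the poorer acyl acceptor and because C-prenylation of F1 competes with O-alkylation.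

**Step 16.** The C4 cation may lose the C3 hydrogen to an isoflav-3-ene and be reprotonated, which would erode the configuration at C3; the acid may also start ionic hydrogenation of a prenyl alkene or cleave the MOM acetal. The fallback is a radical deoxygenation that cannot involve C3. It sets out from 21 and returns at 22. The alcohol is converted with NaH, CS2 and MeI into the xanthate O-[(3R,4R)-5-methoxy-7-(methoxymethoxy)-6-prenyl-3-Ar-3,4-dihydro-2H-chromen-4-yl] S-methyl carbonodithioate F8, which is reduced with Bu3SnH and AIBN in toluene at 80 °C (Barton–McCombie) to 22.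

**Step 18.** Acid may add a hydroxyl across the neighbouring prenyl alkene (4'-OH with the 3'-prenyl group of the hydroxyquinone, or 7-OH with the 6-prenyl group) while the acetal is being removed. Prolonged base may epimerise C3 through a quinone methide tautomer. The fallback changes the protecting group so that no acid meets the hydroxyquinone. It sets out from 22 and returns at 25. Mild methanolysis (HCl, MeOH, rt) of the acetal at the isoflavan stage gives (3R)-5-methoxy-6-prenyl-3-Ar-3,4-dihydro-2H-chromen-7-ol F9. Acetylation (Ac2O, pyridine) gives the 7-acetate F10, and oxidation with (NH4)2Ce(NO3)6 gives the methoxyquinone acetate F11. One short treatment with cold aqueous NaOH under argon cleaves the acetate and the vinylogous methyl ester together, and buffering with NaH2PO4 gives 25.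

**Step 15.** Hydride transfer to a ketone flanked by the C5 methoxy group and an ortho-substituted ring B may be slow, and retro-oxa-Michael opening of the isoflavanone under Et3N may then lower conversion and selectivity. The fallback replaces asymmetric catalysis by resolution. It sets out from 20 and returns at 22. NaBH4 in MeOH reduces 20 to the racemic isoflavan-4-ols F6 (cis/trans mixture), ionic hydrogenation as in step 16 gives the racemic isoflavan F7, and preparative HPLC on a polysaccharide chiral stationary phase separates 22 from its enantiomer.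

## Further compounds

F1 | step 11 | 4-hydroxy-6-methyl-2H-pyran-2-one | CC1=CC(O)=CC(=O)O1
F2 | step 11 | 4-hydroxy-6-methyl-3-(3-methylbut-2-en-1-yl)-2H-pyran-2-one | CC1=CC(O)=C(CC=C(C)C)C(=O)O1
F3 | step 11 | 4-(methoxymethoxy)-6-methyl-3-(3-methylbut-2-en-1-yl)-2H-pyran-2-one | CC1=CC(OCOC)=C(CC=C(C)C)C(=O)O1
F4 | step 11 | 6-{2-hydroxy-3-[2,4,5-trimethoxy-3-(3-methylbut-2-en-1-yl)phenyl]propyl}-4-(methoxymethoxy)-3-(3-methylbut-2-en-1-yl)-2H-pyran-2-one (racemic) | O=C1OC(CC(O)Cc2cc(OC)c(OC)c(CC=C(C)C)c2OC)=CC(OCOC)=C1CC=C(C)C
F5 | step 11 | 4-(methoxymethoxy)-3-(3-methylbut-2-en-1-yl)-6-{2-oxo-3-[2,4,5-trimethoxy-3-(3-methylbut-2-en-1-yl)phenyl]propyl}-2H-pyran-2-one | O=C1OC(CC(=O)Cc2cc(OC)c(OC)c(CC=C(C)C)c2OC)=CC(OCOC)=C1CC=C(C)C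
F6 | step 15 | rac-5-methoxy-7-(methoxymethoxy)-6-(3-methylbut-2-en-1-yl)-3-[2,4,5-trimethoxy-3-(3-methylbut-2-en-1-yl)phenyl]-3,4-dihydro-2H-chromen-4-ol (cis/trans mixture) | COc1c(CC=C(C)C)c(OCOC)cc2c1C(O)C(c1cc(OC)c(OC)c(CC=C(C)C)c1OC)CO2
F7 | step 15 | rac-5-methoxy-7-(methoxymethoxy)-6-(3-methylbut-2-en-1-yl)-3-[2,4,5-trimethoxy-3-(3-methylbut-2-en-1-yl)phenyl]-3,4-dihydro-2H-chromene | COc1c(CC=C(C)C)c(OCOC)cc2c1CC(c1cc(OC)c(OC)c(CC=C(C)C)c1OC)CO2
F8 | step 16 | O-[(3R,4R)-5-methoxy-7-(methoxymethoxy)-6-(3-methylbut-2-en-1-yl)-3-[2,4,5-trimethoxy-3-(3-methylbut-2-en-1-yl)phenyl]-3,4-dihydro-2H-chromen-4-yl] S-methyl carbonodithioate | COc1c(CC=C(C)C)c(OCOC)cc2c1[C@H](OC(=S)SC)[C@H](c1cc(OC)c(OC)c(CC=C(C)C)c1OC)CO2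
F9 | step 18 | (3R)-5-methoxy-6-(3-methylbut-2-en-1-yl)-3-[2,4,5-trimethoxy-3-(3-methylbut-2-en-1-yl)phenyl]-3,4-dihydro-2H-chromen-7-ol | COc1c(CC=C(C)C)c(O)cc2c1C[C@H](c1cc(OC)c(OC)c(CC=C(C)C)c1OC)CO2
F10 | step 18 | (3R)-5-methoxy-6-(3-methylbut-2-en-1-yl)-3-[2,4,5-trimethoxy-3-(3-methylbut-2-en-1-yl)phenyl]-3,4-dihydro-2H-chromen-7-yl acetate | COc1c(CC=C(C)C)c(OC(C)=O)cc2c1C[C@H](c1cc(OC)c(OC)c(CC=C(C)C)c1OC)CO2
F11 | step 18 | (3R)-5-methoxy-3-[4-methoxy-5-(3-methylbut-2-en-1-yl)-3,6-dioxocyclohexa-1,4-dien-1-yl]-6-(3-methylbut-2-en-1-yl)-3,4-dihydro-2H-chromen-7-yl acetate | COc1c(CC=C(C)C)c(OC(C)=O)cc2c1C[C@H](C1=CC(=O)C(OC)=C(CC=C(C)C)C1=O)CO2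
A1 | alternative 1 | cis-fused 1,9-dimethoxy-2,10-bis(3-methylbut-2-en-1-yl)-3-(triisopropylsilyloxy)pterocarpan-8-ol | COc1c(CC=C(C)C)c(O[Si](C(C)C)(C(C)C)C(C)C)cc2c1[C@@H]3Oc4c(CC=C(C)C)c(OC)c(O)cc4[C@@H]3CO2
A2 | alternative 1 | 2-methoxy-3-(3-methylbut-2-en-1-yl)cyclohexa-2,5-diene-1,4-dione | COC1=C(CC=C(C)C)C(=O)C=CC1=O
A3 | alternative 1 | 5-methoxy-6-(3-methylbut-2-en-1-yl)-7-(triisopropylsilyloxy)-2H-chromene | COc1c(CC=C(C)C)c(O[Si](C(C)C)(C(C)C)C(C)C)cc2OCC=Cc12
A4 | alternative 2 | 2-methoxy-5-[(3R)-5-methoxy-7-(methoxymethoxy)-6-(3-methylbut-2-en-1-yl)-3,4-dihydro-2H-chromen-3-yl]-3-(3-methylbut-2-en-1-yl)cyclohexa-2,5-diene-1,4-dione | COc1c(CC=C(C)C)c(OCOC)cc2c1C[C@H](C3=CC(=O)C(OC)=C(CC=C(C)C)C3=O)CO2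
A5 | alternative 2 | 4-hydroxy-3-methoxy-4-{[(3R)-5-methoxy-7-(methoxymethoxy)-6-(3-methylbut-2-en-1-yl)-3,4-dihydro-2H-chromen-3-yl]ethynyl}-2-(3-methylbut-2-en-1-yl)cyclobut-2-en-1-one | COc1c(CC=C(C)C)c(OCOC)cc2c1C[C@H](C#CC1(O)C(OC)=C(CC=C(C)C)C1=O)CO2
A6 | alternative 3 | (3R)-5-methoxy-7-(methoxymethoxy)-6-(3-methylbut-2-en-1-yl)-3-[2,4,5-trimethoxy-3-(3-methylbut-2-en-1-yl)phenyl]-3,4-dihydro-2H-chromene | COc1c(CC=C(C)C)c(OCOC)cc2c1C[C@H](c3cc(OC)c(OC)c(CC=C(C)C)c3OC)CO2
A7 | alternative 3 | (3R)-7-(methoxymethoxy)-3-[2,4,5-trimethoxy-3-(3-methylbut-2-en-1-yl)phenyl]-6-(trimethylsilyl)-3,4-dihydro-2H-chromen-5-yl trifluoromethanesulfonate | C[Si](C)(C)c1c(OCOC)cc2c(c1OS(=O)(=O)C(F)(F)F)C[C@H](c1cc(OC)c(OC)c(CC=C(C)C)c1OC)CO2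
A8 | alternative 3 | 3-methoxy-3-methylbut-1-ene | COC(C)(C)C=C
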